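**Strategy.** The plan rests on cutting ring A of the flavonol at two neighbouring positions: the O1–C8a bond and the C4–C4a bond. Because C4a is flanked by the C5 methoxy group and C8 carries only hydrogen, ring A corresponds to a 3-alkoxyaryne spanning C4a–C8a. In a single operation, fluoride-induced aryne formation followed by addition of benzyloxyacetic acid and O-to-C acyl shift installs the phenolic oxygen, the C4 carbonyl and the future C3 oxygen. The aryne precursor is an ortho-trimethylsilyl aryl triflate bearing two methoxy groups and a benzyloxy group, made from a symmetric hydroquinone. Ring B, carrying the hydroxy-ester-derived side chain, is then attached by Baker–Venkataraman chemistry.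

Key step: step 6

Remark on the chemistry: flavone numbering is used for the target (O1, C2, C3, C4, C4a, C5–C8, C8a; ring A is the benzo ring, ring B the 2-aryl group, ring C the pyranone). The side-chain stereocentre of the target is S. The R-configured hydroxy ester delivers it because the ester carbon becomes a chain CH2, which changes the CIP ranking but not the spatial arrangement. No structure needed correction.

**Route**

Step 1
Reactants: 1 2,3-dimethoxyphenol
Product: 3 2,3-dimethoxybenzene-1,4-diol, via quinone 2 (not isolated)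
Conditions: (KSO3)2NO (2.2 equiv), KH2PO4 buffer, H2O/acetone, 0 °C to rt; EtOAc extract then shaken with aq. Na2S2O4 under Ar
Reagents that add atoms: potassium nitrosodisulfonate, [K+].[K+].[O]N(S(=O)(=O)[O-])S(=O)(=O)[O-]
Why: Teuber oxidation, in which the nitrosodisulfonate radical converts a phenol with a free para position into the p-quinone (here at C4, para to the hydroxyl), followed by dithionite reduction of the quinone in the extract to the hydroquinone, whose two hydroxyls are equivalent by symmetry.

Step 2
Reactants: 3 2,3-dimethoxybenzene-1,4-diol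
Product: 4 4-(benzyloxy)-2,3-dimethoxyphenol
Conditions: BnBr (0.5 equiv relative to 3), K2CO3, acetone, 50 °C, under Ar; surplus 3 recovered
Reagents that add atoms: benzyl bromide, BrCc1ccccc1
Why: Williamson etherification of a symmetric diol, in which either hydroxyl gives the same mono-ether; keeping the bromide limiting should hold back the bis-ether.

Step 3
Reactants: 4 4-(benzyloxy)-2,3-dimethoxyphenol
Product: 5 4-(benzyloxy)-2,3-dimethoxyphenyl N-(propan-2-yl)carbamate
Conditions: i-PrNCO, Et3N (cat.), CH2Cl2, rt
Reagents that add atoms: isopropyl isocyanate, CC(C)N=C=O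
Why: Base-catalysed addition of a phenol to an isocyanate, which installs a carbamate that directs metalation and can later be removed under mild E1cB conditions.

Step 4
Reactants: 5 4-(benzyloxy)-2,3-dimethoxyphenyl N-(propan-2-yl)carbamate
Product: 9 4-(benzyloxy)-2,3-dimethoxy-6-(trimethylsilyl)phenyl N-(propan-2-yl)carbamate, via N-silyl carbamate 6 (not isolated), via aryllithium 7 (not isolated), via bis-silyl carbamate 8 (not isolated)
Conditions: TBSOTf, TMEDA, Et2O, 0 °C to rt; n-BuLi, TMEDA, −78 °C; TMSCl, −78 °C to rt; aq. NaHSO4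
Reagents that add atoms: chlorotrimethylsilane, C[Si](C)(C)Cl
Why: Directed ortho-metalation, in which in-situ N-silylation masks the N–H so that the carbamate cannot lose isocyanate, n-BuLi/TMEDA removes the only hydrogen ortho to the carbamate oxygen (the other ortho carbon carries a methoxy group), the aryllithium is silylated at −78 °C before an anionic Fries shift can set in, and the acidic work-up hydrolyses the N–Si bond.

Step 5
Reactants: 9 4-(benzyloxy)-2,3-dimethoxy-6-(trimethylsilyl)phenyl N-(propan-2-yl)carbamate
Product: 11 4-(benzyloxy)-2,3-dimethoxy-6-(trimethylsilyl)phenyl trifluoromethanesulfonate, via ortho-silylphenol 10 (not isolated)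
Conditions: DBU, Et2NH, MeCN, 40 °C; then PhNTf2, rt
Reagents that add atoms: N-phenylbis(trifluoromethanesulfonimide), O=S(=O)(N(c1ccccc1)S(=O)(=O)C(F)(F)F)C(F)(F)F
Why: DBU deprotonates the N–H and the carbamate fragments by an E1cB pathway to the phenoxide and isopropyl isocyanate, which diethylamine scavenges as a urea, and the phenoxide is then triflated in the same flask by PhNTf2, so the sensitive ortho-silylphenol is never handled.

Step 6
Reactants: 11 4-(benzyloxy)-2,3-dimethoxy-6-(trimethylsilyl)phenyl trifluoromethanesulfonate; 12 benzyloxyacetic acid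
Product: 14 2-(benzyloxy)-1-[4-(benzyloxy)-6-hydroxy-2,3-dimethoxyphenyl]ethan-1-one, via aryne 13 (not isolated)
Conditions: CsF (4 equiv), THF, 125 °C, sealed tube
Reagents that add atoms: none
Why: Fluoride attacks silicon and triflate departs from the neighbouring carbon, so the aryne 13 is released gradually in the presence of cesium benzyloxyacetate. The carboxylate oxygen adds to the aryne carbon remote from the methoxy group (future C8a), and the aryl anion left on the carbon beside that methoxy group (future C4a) attacks the carbonyl of its own ester through a four-membered transition state, which collapses to the ketone and the phenoxide (an O-to-C 1,3-acyl shift of anionic Fries type). The closest known reaction type is the fluoride-mediated addition of carboxylic acids to arynes from 2-silylaryl triflates, which gives ortho-hydroxyaryl ketones at elevated temperature. No ring is closed and no stereocentre is created. The step needs one regiochemical outcome, and the C5 methoxy group secures it: it distorts the aryne so that the remote carbon is the more electrophilic one and it stabilises the developing negative charge on the adjacent carbon inductively, an effect that should outweigh the weak influence of the more distant C7 benzyloxy group. Acyl transfer is favoured over simple protonation of the aryl anion by working in hot aprotic THF with excess CsF, so that no free acid remains.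

Step 7
Reactants: 15 methyl (R)-3-hydroxy-2-methylpropanoate
Product: 16 methyl (R)-3-(benzyloxy)-2-methylpropanoate
Conditions: benzyl 2,2,2-trichloroacetimidate, TfOH (cat.), CH2Cl2/cyclohexane, 0 °C to rt
Reagents that add atoms: benzyl 2,2,2-trichloroacetimidate, N=C(OCc1ccccc1)C(Cl)(Cl)Cl
Why: Acid-catalysed O-benzylation with a trichloroacetimidate, chosen because it avoids base and therefore neither epimerises the α-stereocentre nor triggers β-elimination.

Step 8
Reactants: 16 methyl (R)-3-(benzyloxy)-2-methylpropanoate
Product: 17 (R)-3-(benzyloxy)-2-methylpropanal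
Conditions: i-Bu2AlH (1.05 equiv), CH2Cl2, −78 °C; aq. potassium sodium tartrate (KNaC4H4O6) work-up; used crude at once
Reagents that add atoms: none
Why: Partial reduction of an ester with i-Bu2AlH at −78 °C, where the tetrahedral aluminium hemiacetal (chelated by the β-benzyloxy oxygen) survives until hydrolytic work-up, so the aldehyde is released cold and the α-stereocentre stays intact.

Step 9
Reactants: 17 (R)-3-(benzyloxy)-2-methylpropanal
Product: 18 ({[(2S)-2-methylbut-3-en-1-yl]oxy}methyl)benzene
Conditions: Ph3PCH3Br, KN(SiMe3)2, THF, 0 °C; then 17, −78 °C to 0 °C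
Reagents that add atoms: methyltriphenylphosphonium bromide, C[P+](c1ccccc1)(c1ccccc1)c1ccccc1.[Br-]
Why: Wittig methylenation with the non-stabilised ylide is fast at low temperature and should outrun enolisation of the aldehyde, so the stereocentre keeps its geometry (its descriptor changes from R to S only because the CIP ranking of the substituents changes).

Step 10
Reactants: 18 ({[(2S)-2-methylbut-3-en-1-yl]oxy}methyl)benzene; 19 methyl 3-bromo-4-methoxybenzoate
Product: 21 methyl 3-[(3S)-4-(benzyloxy)-3-methylbutyl]-4-methoxybenzoate, via alkylborane 20 (not isolated)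
Conditions: 9-BBN-H, THF, 0 °C to rt; then 19, PdCl2(dppf) (5 mol%), K3PO4 (aq.), DMF, 60 °C
Reagents that add atoms: none
Why: Anti-Markovnikov hydroboration of the terminal alkene with 9-BBN followed by B-alkyl Suzuki–Miyaura coupling, in which zerovalent palladium inserts into the C–Br bond and the dppf ligand favours reductive elimination over β-hydride elimination; the stereocentre lies two carbons from boron and is untouched.

Step 11
Reactants: 21 methyl 3-[(3S)-4-(benzyloxy)-3-methylbutyl]-4-methoxybenzoate
Product: 22 3-[(3S)-4-(benzyloxy)-3-methylbutyl]-4-methoxybenzoic acid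
Conditions: LiOH·H2O, THF/MeOH/H2O, 40 °C; then 1 M HCl
Reagents that add atoms: lithium hydroxide, [Li+].[OH-]
Why: Saponification of a methyl benzoate by hydroxide (acyl–oxygen cleavage), which leaves the benzyl ether and the remote stereocentre unaffected.

Step 12
Reactants: 22 3-[(3S)-4-(benzyloxy)-3-methylbutyl]-4-methoxybenzoic acid; 14 2-(benzyloxy)-1-[4-(benzyloxy)-6-hydroxy-2,3-dimethoxyphenyl]ethan-1-one
Product: 23 5-(benzyloxy)-2-[(benzyloxy)acetyl]-3,4-dimethoxyphenyl 3-[(3S)-4-(benzyloxy)-3-methylbutyl]-4-methoxybenzoate
Conditions: DCC, DMAP (0.2 equiv), CH2Cl2, 0 °C to rt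
Reagents that add atoms: none
Why: Steglich esterification, in which the O-acylisourea formed from the acid and DCC is passed on by DMAP as an acylpyridinium ion to the hydrogen-bonded phenol under conditions mild enough for the α-benzyloxy ketone.

Step 13
Reactants: 23 5-(benzyloxy)-2-[(benzyloxy)acetyl]-3,4-dimethoxyphenyl 3-[(3S)-4-(benzyloxy)-3-methylbutyl]-4-methoxybenzoate
Product: 25 3,7-bis(benzyloxy)-2-{3-[(3S)-4-(benzyloxy)-3-methylbutyl]-4-methoxyphenyl}-5,6-dimethoxy-4H-chromen-4-one, via 1,3-diketone 24 (not isolated)
Conditions: LiN(SiMe3)2 (3 equiv), THF, −78 to 0 °C; AcOH quench; then AcOH, H2SO4 (cat.), 60 °C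
Reagents that add atoms: none
Why: Baker–Venkataraman rearrangement (the ketone enolate at the benzyloxy-bearing carbon attacks the neighbouring aryl ester and transfers the aroyl group from oxygen to carbon) followed by acid-catalysed cyclodehydration, in which the phenol adds to the aroyl carbonyl in a 6-exo-trig closure and loss of water gives ring C; the stereocentre formed at C2 of the diketone is uncontrolled and is erased when the C2=C3 double bond forms.

Step 14
Reactants: 25 3,7-bis(benzyloxy)-2-{3-[(3S)-4-(benzyloxy)-3-methylbutyl]-4-methoxyphenyl}-5,6-dimethoxy-4H-chromen-4-one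
Product: 26 3,7-dihydroxy-2-{3-[(3S)-4-hydroxy-3-methylbutyl]-4-methoxyphenyl}-5,6-dimethoxy-4H-chromen-4-one
Conditions: H2 (1 atm), Pd(OH)2/C, EtOAc/MeOH, rt
Reagents that add atoms: none
Why: Catalytic hydrogenolysis cleaves the aryl, enol and alkyl benzyl ethers in one operation, while the methyl ethers, the fully substituted C2=C3 bond of the chromone and the side-chain stereocentre should not react.

**Compound list**

1 | 2,3-dimethoxyphenol | COc1cccc(O)c1OC | starting material
2 | 2,3-dimethoxy-1,4-benzoquinone | COC1=C(OC)C(=O)C=CC1=O | intermediate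
3 | 2,3-dimethoxybenzene-1,4-diol | COc1c(O)ccc(O)c1OC | intermediate
4 | 4-(benzyloxy)-2,3-dimethoxyphenol | COc1c(O)ccc(OCc2ccccc2)c1OC | intermediate
5 | 4-(benzyloxy)-2,3-dimethoxyphenyl N-(propan-2-yl)carbamate | COc1c(OC(=O)NC(C)C)ccc(OCc2ccccc2)c1OC | intermediate
6 | 4-(benzyloxy)-2,3-dimethoxyphenyl N-[tert-butyl(dimethyl)silyl]-N-(propan-2-yl)carbamate | COc1c(OC(=O)N(C(C)C)[Si](C)(C)C(C)(C)C)ccc(OCc2ccccc2)c1OC | intermediate
7 | 6-lithio derivative of 6 (aryllithium ortho to the carbamate oxygen) | COc1c(OC(=O)N(C(C)C)[Si](C)(C)C(C)(C)C)c([Li])cc(OCc2ccccc2)c1OC | intermediate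
8 | 4-(benzyloxy)-2,3-dimethoxy-6-(trimethylsilyl)phenyl N-[tert-butyl(dimethyl)silyl]-N-(propan-2-yl)carbamate | COc1c(OC(=O)N(C(C)C)[Si](C)(C)C(C)(C)C)c([Si](C)(C)C)cc(OCc2ccccc2)c1OC | intermediate
9 | 4-(benzyloxy)-2,3-dimethoxy-6-(trimethylsilyl)phenyl N-(propan-2-yl)carbamate | COc1c(OC(=O)NC(C)C)c([Si](C)(C)C)cc(OCc2ccccc2)c1OC | intermediate
10 | 4-(benzyloxy)-2,3-dimethoxy-6-(trimethylsilyl)phenol | COc1c(O)c([Si](C)(C)C)cc(OCc2ccccc2)c1OC | intermediate
11 | 4-(benzyloxy)-2,3-dimethoxy-6-(trimethylsilyl)phenyl trifluoromethanesulfonate | COc1c(OS(=O)(=O)C(F)(F)F)c([Si](C)(C)C)cc(OCc2ccccc2)c1OC | intermediate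
12 | benzyloxyacetic acid | O=C(O)COCc1ccccc1 | starting material
13 | 5-(benzyloxy)-3,4-dimethoxybenzyne (1,2-didehydrobenzene; triple bond between C1 and C2, methoxy on C3 and C4) | COC1=C(OC)C(OCc2ccccc2)=CC#C1 | intermediate
14 | 2-(benzyloxy)-1-[4-(benzyloxy)-6-hydroxy-2,3-dimethoxyphenyl]ethan-1-one | COc1c(OC)c(OCc2ccccc2)cc(O)c1C(=O)COCc1ccccc1 | intermediate
15 | methyl (R)-3-hydroxy-2-methylpropanoate | COC(=O)[C@H](C)CO | starting material
16 | methyl (R)-3-(benzyloxy)-2-methylpropanoate | COC(=O)[C@H](C)COCc1ccccc1 | intermediate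
17 | (R)-3-(benzyloxy)-2-methylpropanal | O=C[C@H](C)COCc1ccccc1 | intermediate
18 | ({[(2S)-2-methylbut-3-en-1-yl]oxy}methyl)benzene | C=C[C@H](C)COCc1ccccc1 | intermediate
19 | methyl 3-bromo-4-methoxybenzoate | COC(=O)c1ccc(OC)c(Br)c1 | starting material
20 | 9-[(3S)-4-(benzyloxy)-3-methylbutyl]-9-borabicyclo[3.3.1]nonane | C1CCC2CCCC1B2CC[C@H](C)COCc1ccccc1 | intermediate
21 | methyl 3-[(3S)-4-(benzyloxy)-3-methylbutyl]-4-methoxybenzoate | COC(=O)c1ccc(OC)c(CC[C@H](C)COCc2ccccc2)c1 | intermediate
22 | 3-[(3S)-4-(benzyloxy)-3-methylbutyl]-4-methoxybenzoic acid | OC(=O)c1ccc(OC)c(CC[C@H](C)COCc2ccccc2)c1 | intermediate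
23 | 5-(benzyloxy)-2-[(benzyloxy)acetyl]-3,4-dimethoxyphenyl 3-[(3S)-4-(benzyloxy)-3-methylbutyl]-4-methoxybenzoate | COc1c(OC)c(OCc2ccccc2)cc(OC(=O)c2ccc(OC)c(CC[C@H](C)COCc3ccccc3)c2)c1C(=O)COCc1ccccc1 | intermediate
24 | 2-(benzyloxy)-1-[4-(benzyloxy)-6-hydroxy-2,3-dimethoxyphenyl]-3-{3-[(3S)-4-(benzyloxy)-3-methylbutyl]-4-methoxyphenyl}propane-1,3-dione (mixture at C2 of the dione) | COc1ccc(C(=O)C(OCc2ccccc2)C(=O)c2c(O)cc(OCc3ccccc3)c(OC)c2OC)cc1CC[C@H](C)COCc1ccccc1 | intermediate
25 | 3,7-bis(benzyloxy)-2-{3-[(3S)-4-(benzyloxy)-3-methylbutyl]-4-methoxyphenyl}-5,6-dimethoxy-4H-chromen-4-one | COc1ccc(-c2oc3cc(OCc4ccccc4)c(OC)c(OC)c3c(=O)c2OCc2ccccc2)cc1CC[C@H](C)COCc1ccccc1 | intermediate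
26 | 3,7-dihydroxy-2-{3-[(3S)-4-hydroxy-3-methylbutyl]-4-methoxyphenyl}-5,6-dimethoxy-4H-chromen-4-one | COc1ccc(-c2oc3cc(O)c(OC)c(OC)c3c(=O)c2O)cc1CC[C@H](C)CO | target

**Summary**

Total step count: 14.
Longest linear sequence: 9 steps (steps 1 to 6, then 12 to 14); the ring B branch (steps 7 to 11) joins at step 12.

Steps most likely to fail:

1. Step 6. The aryl anion formed after carboxylate addition may be protonated before it reaches its own ester carbonyl, so that the sequence halts at O-arylation, or the product phenoxide may add to a second aryne. The fallback sets out from 11 and returns at 14. The same aryne is generated with CsF in DMF as solvent at rt. Formal insertion into the formamide C=O bond with the same orientation (oxygen to the remote carbon, carbon next to the methoxy group) and aqueous work-up should give 4-(benzyloxy)-6-hydroxy-2,3-dimethoxybenzaldehyde F1. Addition of benzyloxymethyllithium (from Bu3SnCH2OBn and n-BuLi, THF, −78 °C, two equivalents because of the free phenol) should give racemic 2-(benzyloxy)-1-[4-(benzyloxy)-6-hydroxy-2,3-dimethoxyphenyl]ethan-1-ol F2. Oxidation of this benzylic alcohol with MnO2 in CH2Cl2 returns ketone 14.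

2. Step 4. Deprotonation at the benzylic CH2 of the benzyl ether (leading to Wittig rearrangement) or carbamoyl migration in the aryllithium may compete with ortho-silylation. The fallback sets out from 4 and returns at 11, and avoids any deprotonation by strong base. Amine-catalysed ortho-bromination (NBS, i-Pr2NH cat., CH2Cl2, 0 °C) should give 4-(benzyloxy)-6-bromo-2,3-dimethoxyphenol F3. Silylation with HN(SiMe3)2 (neat, 80 °C) gives [4-(benzyloxy)-6-bromo-2,3-dimethoxyphenoxy]trimethylsilane F4. n-BuLi (THF, −100 to −78 °C) then effects bromine–lithium exchange and the 1,3 O-to-C silyl shift (retro-Brook rearrangement) to the lithium salt of 10, which Tf2O converts into 11.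

3. Step 13. Cleavage of the aryl ester or retro-Claisen fragmentation of the crowded diketone may outrun acyl transfer, and the acid treatment may remove a benzyl group or the C5 methyl ether. The fallback sets out from 14 (together with acid 22), bypasses ester 23 and returns at 25. Acid 22 is dehydrated to 3-[(3S)-4-(benzyloxy)-3-methylbutyl]-4-methoxybenzoic anhydride F5 (DCC, 0.5 equiv, CH2Cl2). Ketone 14 is then heated with F5 and Et3N at 160 °C (Allan–Robinson condensation: O-aroylation, C-aroylation and ring closure in one pot without strong acid or amide base). The acid 22 released is recovered.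

**Further compounds**

F1 | step 6 | 4-(benzyloxy)-6-hydroxy-2,3-dimethoxybenzaldehyde | COc1c(OC)c(OCc2ccccc2)cc(O)c1C=O
F2 | step 6 | 2-(benzyloxy)-1-[4-(benzyloxy)-6-hydroxy-2,3-dimethoxyphenyl]ethan-1-ol (racemic) | COc1c(OC)c(OCc2ccccc2)cc(O)c1C(O)COCc1ccccc1
F3 | step 4 | 4-(benzyloxy)-6-bromo-2,3-dimethoxyphenol | COc1c(O)c(Br)cc(OCc2ccccc2)c1OC
F4 | step 4 | [4-(benzyloxy)-6-bromo-2,3-dimethoxyphenoxy]trimethylsilane | COc1c(O[Si](C)(C)C)c(Br)cc(OCc2ccccc2)c1OC
F5 | step 13 | 3-[(3S)-4-(benzyloxy)-3-methylbutyl]-4-methoxybenzoic anhydride | COc1ccc(C(=O)OC(=O)c2ccc(OC)c(CC[C@H](C)COCc3ccccc3)c2)cc1CC[C@H](C)COCc1ccccc1
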